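The furan ring is opened across C2=C3, and both carbons are traced back to carbonyl carbons: C2 to the carbonyl of a 2,4-bis(benzyloxy)benzoate on O1, C3 to the ketone carbon of an acetyl group on C3a of ring A. One low-valent titanium reductive coupling joins these two electrophilic carbons, closes the furan ring and delivers the 2-aryl-3-methylbenzofuran in aromatic form; the methyl group is oxidised to the C3 formyl group afterwards. The precursor is an acylphloroglucinol ester: an acetophenone bearing the aroyl ester on its less hindered phenol, a silyl ether on the other phenol, the methoxy group and the silylated 3-hydroxy-3-methylbutyl chain.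

Key step: step 7

Remark on the chemistry: the ring system is numbered as a benzofuran (O1, C2, C3, C3a, C4 to C7, C7a; ring A is the benzo ring), acetophenone ring positions carry primes, and the target is achiral, so no stereocentre has to be set.

Step 1
Reactants: 1 2',6'-dihydroxy-4'-methoxyacetophenone; 2 prenyl bromide (1-bromo-3-methylbut-2-ene)
Product: 3 2',6'-dihydroxy-4'-methoxy-3'-(3-methylbut-2-en-1-yl)acetophenone
Conditions: 2 (0.9 equiv), 10% aq KOH, 0 °C to rt
Reagents that add atoms: none
Why: C-alkylation of the ambident acylphloroglucinol phenoxide by an allylic bromide in water, where hydrogen bonding to the phenoxide oxygen steers the soft electrophile to carbon; the two free ring positions of 1 are equivalent, so only one mono-C-prenyl compound can form, and a slight deficit of 2 limits double alkylation.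

Step 2
Reactants: 4 2,4-dihydroxybenzoic acid
Product: 5 benzyl 2,4-bis(benzyloxy)benzoate
Conditions: BnBr (3.3 equiv), K2CO3, DMF, 60 °C
Reagents that add atoms: benzyl bromide, BrCc1ccccc1
Why: Williamson etherification of both phenols and O-alkylation of the carboxylate under standard carbonate conditions should benzylate all three acidic OH groups.

Step 3
Reactants: 5 benzyl 2,4-bis(benzyloxy)benzoate
Product: 6 2,4-bis(benzyloxy)benzoic acid
Conditions: KOH, MeOH/THF/H2O, reflux; then aq HCl
Reagents that add atoms: potassium hydroxide, [K+].[OH-]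
Why: Saponification cleaves only the benzyl ester, since aryl benzyl ethers are inert to hydroxide, and acidification releases the free acid.

Step 4
Reactants: 6 2,4-bis(benzyloxy)benzoic acid; 3 2',6'-dihydroxy-4'-methoxy-3'-(3-methylbut-2-en-1-yl)acetophenone
Product: 8 2-acetyl-3-hydroxy-5-methoxy-4-(3-methylbut-2-en-1-yl)phenyl 2,4-bis(benzyloxy)benzoate, via 2,4-bis(benzyloxy)benzoyl chloride 7 (not isolated)
Conditions: (COCl)2, cat. DMF, CH2Cl2, 0 °C to rt, evaporate; then add to 3, Et3N, CH2Cl2, −20 to 0 °C
Reagents that add atoms: none
Why: Vilsmeier-type activation turns the acid into its chloride, which acylates the phenoxide of 3 by nucleophilic acyl substitution at the less hindered 6'-OH, because the 2'-OH sits between the prenyl and acetyl groups and stays hydrogen-bonded to the ketone; one equivalent of acid chloride at low temperature limits bis-acylation.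

Step 5
Reactants: 8 2-acetyl-3-hydroxy-5-methoxy-4-(3-methylbut-2-en-1-yl)phenyl 2,4-bis(benzyloxy)benzoate
Product: 9 2-acetyl-3-hydroxy-4-(3-hydroxy-3-methylbutyl)-5-methoxyphenyl 2,4-bis(benzyloxy)benzoate
Conditions: Co(acac)2 (20 mol %), PhSiH3, O2 (1 atm), THF, rt
Reagents that add atoms: dioxygen, O=O
Why: Mukaiyama hydration, in which hydrogen-atom transfer from a cobalt hydride to the trisubstituted alkene gives the tertiary radical that is trapped by O2 and reduced by the silane to the Markovnikov tertiary alcohol; the neutral conditions spare the aryl ester, the ketone and the benzyl ethers and avoid acid-induced chroman formation.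

Step 6
Reactants: 9 2-acetyl-3-hydroxy-4-(3-hydroxy-3-methylbutyl)-5-methoxyphenyl 2,4-bis(benzyloxy)benzoate
Product: 10 2-acetyl-3-(tert-butyldimethylsilyloxy)-4-[3-(tert-butyldimethylsilyloxy)-3-methylbutyl]-5-methoxyphenyl 2,4-bis(benzyloxy)benzoate
Conditions: TBSOTf (3 equiv), 2,6-lutidine, CH2Cl2, 0 °C to rt
Reagents that add atoms: tert-butyldimethylsilyl trifluoromethanesulfonate, CC(C)(C)[Si](C)(C)OS(=O)(=O)C(F)(F)F
Why: Silylation with a silyl triflate is strong enough for both the hindered hydrogen-bonded phenol and the tertiary alcohol, while 2,6-lutidine is too weak a base to enolise the ketone or to start a Baker–Venkataraman acyl shift of the aryl ester.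

Step 7
Reactants: 10 2-acetyl-3-(tert-butyldimethylsilyloxy)-4-[3-(tert-butyldimethylsilyloxy)-3-methylbutyl]-5-methoxyphenyl 2,4-bis(benzyloxy)benzoate
Product: 11 2-[2,4-bis(benzyloxy)phenyl]-4-(tert-butyldimethylsilyloxy)-5-[3-(tert-butyldimethylsilyloxy)-3-methylbutyl]-6-methoxy-3-methylbenzofuran
Conditions: TiCl3 (6 equiv), Zn dust (12 equiv), DME, reflux, 2 h; then 10 in DME by syringe pump (high dilution), reflux
Reagents that add atoms: none
Why: Low-valent titanium made from TiCl3 and zinc transfers an electron to the aryl ketone, the titanium-bound ketyl carbon (future C3) adds to the carbonyl of the neighbouring ester (future C2), and the titanium diolate formed is deoxygenated, which delivers the C2=C3 double bond and with it the aromatic furan ring without a separate dehydration. The closest known reaction type is the McMurry-type keto ester coupling of 2-acyloxyaryl ketones to 2,3-disubstituted benzofurans. The furan ring closes in the 5-exo-trig mode (ketyl carbon onto the exocyclic C=O of the ester), the ester oxygen is kept as O1, and no stereocentre is created. The step needs ketone–ester ring closure to win over ketone–ketone pinacol dimerisation and plain ketone reduction: the ortho relation of the acetyl and acyloxy groups makes the five-membered closure fast, the two ortho substituents shield the ketone from a second molecule, and syringe-pump addition into a dilute refluxing slurry keeps the stationary ketyl concentration low. Benzyl ethers, silyl ethers and the aryl methyl ether are expected to be inert to the reagent.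

Step 8
Reactants: 11 2-[2,4-bis(benzyloxy)phenyl]-4-(tert-butyldimethylsilyloxy)-5-[3-(tert-butyldimethylsilyloxy)-3-methylbutyl]-6-methoxy-3-methylbenzofuran
Product: 13 2-[2,4-bis(benzyloxy)phenyl]-4-(tert-butyldimethylsilyloxy)-5-[3-(tert-butyldimethylsilyloxy)-3-methylbutyl]-6-methoxybenzofuran-3-carbaldehyde, via 3-(hydroxymethyl)benzofuran 12 (not isolated)
Conditions: DDQ (2.5 equiv), 1,4-dioxane/H2O (10:1), rt
Reagents that add atoms: water, O
Why: DDQ benzylic oxidation, in which hydride abstraction from the C3 methyl group gives a cation stabilised through C2 by O1 and the 2,4-dialkoxyaryl ring, water traps it as alcohol 12 and a second equivalent of DDQ oxidises this to the aldehyde, which deactivates the ring system against further oxidation; the C5 methylene lies between two ortho substituents that keep its C–H bonds out of alignment with the π system, and plain benzyl ethers are inert to DDQ at room temperature.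

Step 9
Reactants: 13 2-[2,4-bis(benzyloxy)phenyl]-4-(tert-butyldimethylsilyloxy)-5-[3-(tert-butyldimethylsilyloxy)-3-methylbutyl]-6-methoxybenzofuran-3-carbaldehyde
Product: 14 2-[2,4-bis(benzyloxy)phenyl]-4-hydroxy-5-(3-hydroxy-3-methylbutyl)-6-methoxybenzofuran-3-carbaldehyde
Conditions: Bu4NF, THF, 0 °C to 45 °C
Reagents that add atoms: none
Why: Fluoride-mediated desilylation should cleave the aryl silyl ether at once and the tertiary silyl ether on gentle warming, and because the medium is never acidic the side-chain alcohol cannot close onto the C4 phenol to give a chroman.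

Step 10
Reactants: 14 2-[2,4-bis(benzyloxy)phenyl]-4-hydroxy-5-(3-hydroxy-3-methylbutyl)-6-methoxybenzofuran-3-carbaldehyde
Product: 15 2-(2,4-dihydroxyphenyl)-4-hydroxy-5-(3-hydroxy-3-methylbutyl)-6-methoxybenzofuran-3-carbaldehyde
Conditions: H2 (1 atm), 10% Pd/C, EtOAc, rt
Reagents that add atoms: none
Why: Hydrogenolysis of the two aryl benzyl ethers over Pd/C is expected to be faster than reduction of the C3 aldehyde, a vinylogous ester carbonyl that is hydrogen-bonded to the C4 hydroxyl, and the reaction is stopped after uptake of two equivalents of H2.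

Compound list
1 | 2',6'-dihydroxy-4'-methoxyacetophenone | CC(=O)c1c(O)cc(OC)cc1O | starting material
2 | prenyl bromide (1-bromo-3-methylbut-2-ene) | CC(C)=CCBr | starting material
3 | 2',6'-dihydroxy-4'-methoxy-3'-(3-methylbut-2-en-1-yl)acetophenone | CC(=O)c1c(O)cc(OC)c(CC=C(C)C)c1O | intermediate
4 | 2,4-dihydroxybenzoic acid | O=C(O)c1ccc(O)cc1O | starting material
5 | benzyl 2,4-bis(benzyloxy)benzoate | O=C(OCc1ccccc1)c1ccc(OCc2ccccc2)cc1OCc1ccccc1 | intermediate
6 | 2,4-bis(benzyloxy)benzoic acid | O=C(O)c1ccc(OCc2ccccc2)cc1OCc1ccccc1 | intermediate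
7 | 2,4-bis(benzyloxy)benzoyl chloride | O=C(Cl)c1ccc(OCc2ccccc2)cc1OCc1ccccc1 | intermediate (not isolated)
8 | 2-acetyl-3-hydroxy-5-methoxy-4-(3-methylbut-2-en-1-yl)phenyl 2,4-bis(benzyloxy)benzoate | CC(=O)c1c(OC(=O)c2ccc(OCc3ccccc3)cc2OCc2ccccc2)cc(OC)c(CC=C(C)C)c1O | intermediate
9 | 2-acetyl-3-hydroxy-4-(3-hydroxy-3-methylbutyl)-5-methoxyphenyl 2,4-bis(benzyloxy)benzoate | CC(=O)c1c(OC(=O)c2ccc(OCc3ccccc3)cc2OCc2ccccc2)cc(OC)c(CCC(C)(C)O)c1O | intermediate
10 | 2-acetyl-3-(tert-butyldimethylsilyloxy)-4-[3-(tert-butyldimethylsilyloxy)-3-methylbutyl]-5-methoxyphenyl 2,4-bis(benzyloxy)benzoate | CC(=O)c1c(OC(=O)c2ccc(OCc3ccccc3)cc2OCc2ccccc2)cc(OC)c(CCC(C)(C)O[Si](C)(C)C(C)(C)C)c1O[Si](C)(C)C(C)(C)C | intermediate (key-step precursor)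
11 | 2-[2,4-bis(benzyloxy)phenyl]-4-(tert-butyldimethylsilyloxy)-5-[3-(tert-butyldimethylsilyloxy)-3-methylbutyl]-6-methoxy-3-methylbenzofuran | Cc1c(-c2ccc(OCc3ccccc3)cc2OCc2ccccc2)oc2cc(OC)c(CCC(C)(C)O[Si](C)(C)C(C)(C)C)c(O[Si](C)(C)C(C)(C)C)c12 | intermediate (key-step product)
12 | {2-[2,4-bis(benzyloxy)phenyl]-4-(tert-butyldimethylsilyloxy)-5-[3-(tert-butyldimethylsilyloxy)-3-methylbutyl]-6-methoxybenzofuran-3-yl}methanol | OCc1c(-c2ccc(OCc3ccccc3)cc2OCc2ccccc2)oc2cc(OC)c(CCC(C)(C)O[Si](C)(C)C(C)(C)C)c(O[Si](C)(C)C(C)(C)C)c12 | intermediate (not isolated)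
13 | 2-[2,4-bis(benzyloxy)phenyl]-4-(tert-butyldimethylsilyloxy)-5-[3-(tert-butyldimethylsilyloxy)-3-methylbutyl]-6-methoxybenzofuran-3-carbaldehyde | O=Cc1c(-c2ccc(OCc3ccccc3)cc2OCc2ccccc2)oc2cc(OC)c(CCC(C)(C)O[Si](C)(C)C(C)(C)C)c(O[Si](C)(C)C(C)(C)C)c12 | intermediate
14 | 2-[2,4-bis(benzyloxy)phenyl]-4-hydroxy-5-(3-hydroxy-3-methylbutyl)-6-methoxybenzofuran-3-carbaldehyde | O=Cc1c(-c2ccc(OCc3ccccc3)cc2OCc2ccccc2)oc2cc(OC)c(CCC(C)(C)O)c(O)c12 | intermediate
15 | 2-(2,4-dihydroxyphenyl)-4-hydroxy-5-(3-hydroxy-3-methylbutyl)-6-methoxybenzofuran-3-carbaldehyde | COc1cc2oc(-c3ccc(O)cc3O)c(C=O)c2c(O)c1CCC(C)(C)O | target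

Total step count: 10.
Longest linear sequence: 9 steps (from 4 through steps 2, 3, 4, 5, 6, 7, 8, 9 and 10; the branch from 1 is 8 steps).

Three steps most likely to fail

Step 7 (key step). The hindered, twisted ketone may be reduced or may dimerise by pinacol coupling before its ketyl closes onto the electron-rich ester, and the hot Lewis-acidic titanium chloride medium may strip the crowded aryl silyl ether. The fallback makes the same C2=C3 bond with reversed polarity at C3, by an intramolecular Wittig olefination of the ester carbonyl. It sets out from 10: i-Bu2AlH (CH2Cl2, −78 °C) would reduce the ketone and cleave the aryl ester to the racemic hydroxybenzyl alcohol 3-(tert-butyldimethylsilyloxy)-4-[3-(tert-butyldimethylsilyloxy)-3-methylbutyl]-2-(1-hydroxyethyl)-5-methoxyphenol F1. PPh3·HBr (MeCN, rt) would convert this, through the ortho-quinone methide, into {1-[2-(tert-butyldimethylsilyloxy)-3-[3-(tert-butyldimethylsilyloxy)-3-methylbutyl]-6-hydroxy-4-methoxyphenyl]ethyl}triphenylphosphonium bromide F2. Acylation of the free phenol of F2 with acid chloride 7 (freshly made from 6) and ylide formation with Et3N in refluxing toluene would then close the furan ring and come back to the route at 11.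

Step 8. Hydride abstraction may lose its site selectivity (attack at the C5 methylene or at the benzyl ether methylenes), or the electron-rich benzofuran may be degraded by over-oxidation. The fallback replaces electron-transfer oxidation by a two-stage route through the isolated alcohol and makes no new compound (F0). Setting out from 11, a Riley oxidation with SeO2 (1,4-dioxane, reflux), which proceeds by an ene reaction and a [2,3]-shift at the allylic methyl of the furan double bond and does not depend on the oxidation potential of the arene, should give alcohol 12, now isolated, possibly with some aldehyde. MnO2 (CH2Cl2, rt) would complete the oxidation and come back to the route at 13.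

Step 1. O-alkylation and a second C-alkylation may compete with the wanted mono-C-prenylation. The fallback moves the prenyl group from oxygen to carbon in a separate step. Setting out from 1, K2CO3 and 2 in refluxing acetone would give the mono-ether 2'-hydroxy-4'-methoxy-6'-(3-methylbut-2-en-1-yloxy)acetophenone F3, in which the remaining phenol stays chelated to the ketone. A thermal para-Claisen–Cope rearrangement (N,N-diethylaniline, reflux) would then deliver the intact prenyl group to a ring carbon; because the ring is symmetric, migration to either free position gives the same compound, and the sequence comes back to the route at 3.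

Further compounds
F1 | step 7 | 3-(tert-butyldimethylsilyloxy)-4-[3-(tert-butyldimethylsilyloxy)-3-methylbutyl]-2-(1-hydroxyethyl)-5-methoxyphenol (racemic) | CC(O)c1c(O)cc(OC)c(CCC(C)(C)O[Si](C)(C)C(C)(C)C)c1O[Si](C)(C)C(C)(C)C
F2 | step 7 | {1-[2-(tert-butyldimethylsilyloxy)-3-[3-(tert-butyldimethylsilyloxy)-3-methylbutyl]-6-hydroxy-4-methoxyphenyl]ethyl}triphenylphosphonium bromide (racemic) | CC(c1c(O)cc(OC)c(CCC(C)(C)O[Si](C)(C)C(C)(C)C)c1O[Si](C)(C)C(C)(C)C)[P+](c1ccccc1)(c1ccccc1)c1ccccc1.[Br-]
F0 | step 8 | none | none
F3 | step 1 | 2'-hydroxy-4'-methoxy-6'-(3-methylbut-2-en-1-yloxy)acetophenone | CC(=O)c1c(O)cc(OC)cc1OCC=C(C)C
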